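The numbers come from no measurement; what happens was integrated by code.

The dimer number is 2.76: the rate at which full-strength reagent goes into homo dimer, over the rate at which the chain takes full-strength starting material.

    reagent + first chain carrier ⇌ product + second chain carrier (K1 = 25, k1 = 1.7 × 10⁶ M⁻¹ s⁻¹)
    initiator → 2 initiating radical (k2 = 8.3 × 10⁻⁶ s⁻¹)
    starting material + second chain carrier → by-product + first chain carrier (k3 = 29000 M⁻¹ s⁻¹)
    first chain carrier → ended carrier (k4 = 5.9 s⁻¹)
    2 reagent → homo dimer (k5 = 0.0082 M⁻¹ s⁻¹)
    starting material + initiating radical → capped initiator + first chain carrier (k6 = 2.8 × 10⁶ M⁻¹ s⁻¹)
    2 second chain carrier → ended chains (k7 = 6.4 × 10⁸ M⁻¹ s⁻¹)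

| setting | Sunday's | Monday's | Wednesday's | Tuesday's |
|---|---|---|---|---|
| starting material | 0.031 M | 0.031 M | 0.031 M | 0.031 M |
| reagent | 0.0310 M | 0.0310 M | 0.0310 M | 0.0310 M (fed, over 12.0 h) |
| initiator | 3.1 mM | 3.1 mM | 3.1 mM | 3.1 mM |
| time | 15 h | 15 h |  | 15 h |
| remark | everything together in a closed stirred flask, run for 15 h | plug flow through a tube for 15 h, no back-mixing | one stirred flow tank at steady state, fed with the mixture as stated, mean residence time 15 h | a stirred flask in which reagent is dosed at a steady rate over 12.0 h without added volume, worked up at 15 h |

- for a step with 2 of a species take k times the square, and two of it per event
- the stated concentrations are those of everything mixed, before any reaction; amounts are the same in each set-up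
- the feed brings no volume worth counting
- run time (Sunday's): 15 h

1. the set-up with the highest amount of product at the outlet or at the end, in percent of the starting material put in ("none" if the first two lie within 2 percentage points) (Sunday's / Monday's / Wednesday's / Tuesday's / none)
2. amount of product at the outlet or at the end, in percent of the starting material put in, Sunday's
3. amount of product at the outlet or at the end, in percent of the starting material put in, Monday's
4. amount of product at the outlet or at the end, in percent of the starting material put in, Wednesday's
5. amount of product at the outlet or at the end, in percent of the starting material put in, Tuesday's

I find that number by freezing two things. I hold the second chain carrier at 6.34 × 10⁻⁹ M, where radicals made balance carriers ended in pairs. Starting material then falls pseudo-first-order, with a time of 1.51 h. The initiator's half-life of 23 h is longer than that time, so over that time I hold the initiator at its charge.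

Let a be the fraction of starting material left and b the fraction of reagent left. Of the reagent lost at any moment, the share going to product is a/(a + D·b²), with D the dimer number. The a of the middle row is the whole charge less the product I reckon on the way down to that row.

| b | a | share to product |
|---|---|---|
| 1 | 1 | 0.266 |
| 0.5 | 0.786 | 0.532 |
| 0 | any | 1 |

The top row says that at first about a quarter of the lost reagent becomes product. By the middle row it is about half, and the bottom row loses nothing to homo dimer. Taking each stretch between rows at the mean of its two shares, and the two stretches equally, gives 58.2% for Sunday's, and 58.2% for Monday's, whose tube is the same flask laid out in time.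

The chain's time is shorter than Tuesday's dosing time and Wednesday's residence time, so I expect reagent to stand low in both and read them from the bottom row. In Wednesday's tank, I reckon initiator at 0.691 of its charge, and the residence time is then 8.25 times the chain's time there, which gives 89.2%. For Tuesday's I subtract the fraction of starting material I reckon taken by initiating radicals, 0.0722, which gives 92.8%. My choice is Tuesday's.

The forecast gives 58%, 58%, 81% and 91% and names Tuesday's, holding that “the stirred tank and especially slow dosing keep reagent concentration low and suppress the second-order loss”.

The simulation gives 58.2%, 58.2%, 84.6% and 93.3%, with Tuesday's highest.

Monday's homo dimer step has >99.9% of its turnover behind it after 1.50 h, and the step of starting material with second chain carrier has reached the midpoint of its turnover at 0.523 h. At the end Monday's holds 0% of its reagent and 35.3% of its starting material. A flask like Monday's with 7.8 × 10⁻⁴ M of initiator has a dimer number of 5.51, and the same three rows give 48.0%. That flask gives 46.4%.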